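## Retrosynthetic overview

- The target is reached from a trans-diol by acylation of the secondary hydroxyl with O-acetyl-protected p-coumaric acid; the diol comes from a β-hydroxy ketone by hydroxyl-directed reduction.
- The bicyclic ketone is opened between the carbonyl carbon C-6 and the ring CH2 C-7 (hydroazulene locants of the compound names): rhodium-catalysed intramolecular hydroacylation of a 4,6-dienal adds acyl and H across a 1-isopropenylcyclopentene.
- Enabling feature: in the seven-membered ring, O=C-6, C-7H2, C-8(CH3)=C-8a and C-3a–H form a cyclohept-3-enone unit. The acyl carbon and the ring-fusion H therefore sit 1,4 across a diene (C-7=C-8–C-8a=C-3a) whose fully substituted end lies in the five-membered ring.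
- The dienal comes from an auxiliary-controlled enolate alkylation (sets C-5) of a β-silyloxy imide with a cyclopentenylmethyl bromide, then Suzuki isopropenylation of the enol triflate.
- Ring order: the cyclopentane is taken from (S)-pulegone by Favorskii contraction and ozonolysis (C-3 methyl centre from the chiral pool); the seven-membered ring is closed second and last.

Key step: step 12

Remark: (S)-(−)-pulegone, (R)-4-benzyloxazolidin-2-one, 3-hydroxy-3-methylbutanoic acid, isopropenylboronic acid pinacol ester and (E)-4-acetoxycinnamic acid are taken as commercial.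

## Route

Step 1
Reactants: 1 (S)-(−)-pulegone
Product: 3 methyl (5S)-5-methyl-2-(propan-2-ylidene)cyclopentane-1-carboxylate (methyl pulegenate, mixture at C-1), via pulegone dibromide 2 (not isolated)
Conditions: Br2, Et2O, 0 °C; then NaOMe, MeOH, reflux
Reagents that add atoms: sodium methoxide, [Na+].[O-]C
Why: Favorskii rearrangement: the α'-enolate of dibromide 2 closes a cyclopropanone, methoxide opens it and the carbanion expels the second bromide, which contracts the ring and regenerates the isopropylidene group without touching the methyl-bearing stereocentre.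

Step 2
Reactants: 3 methyl pulegenate
Product: 5 methyl (1RS,2S)-2-methyl-5-oxocyclopentane-1-carboxylate, via secondary ozonide 4 (not isolated)
Conditions: O3, CH2Cl2, −78 °C; then Me2S, −78 °C to rt
Reagents that add atoms: ozone, O=[O+][O-]
Why: Ozonolysis with reductive work-up should cleave the tetrasubstituted isopropylidene alkene to the β-keto ester and acetone; no stereocentre is involved.

Step 3
Reactants: 5 β-keto ester
Product: 6 methyl (5S)-5-methyl-2-[(trifluoromethanesulfonyl)oxy]cyclopent-1-ene-1-carboxylate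
Conditions: Tf2O, i-Pr2NEt, CH2Cl2, −78 °C to 0 °C
Reagents that add atoms: trifluoromethanesulfonic anhydride, O=S(=O)(OS(=O)(=O)C(F)(F)F)C(F)(F)F
Why: Enol triflate formation from the conjugated β-keto ester enolate fixes the double bond between the former ketone carbon and the ester-bearing carbon, so the mixture at that carbon converges to one compound.

Step 4
Reactants: 6 enol triflate ester
Product: 7 (3S)-2-(hydroxymethyl)-3-methylcyclopent-1-en-1-yl trifluoromethanesulfonate
Conditions: i-Bu2AlH (2.5 equiv), CH2Cl2, −78 °C; aq. potassium sodium tartrate (KNaC4H4O6) work-up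
Reagents that add atoms: none
Why: 1,2-Reduction of the conjugated ester with i-Bu2AlH at low temperature should give the allylic alcohol, the vinyl triflate being inert to the hydride.

Step 5
Reactants: 7 allylic alcohol
Product: 8 (3S)-2-(bromomethyl)-3-methylcyclopent-1-en-1-yl trifluoromethanesulfonate
Conditions: CBr4, PPh3, CH2Cl2, 0 °C
Reagents that add atoms: carbon tetrabromide, BrC(Br)(Br)Br
Why: The Appel reaction converts the primary allylic alcohol into the bromide under neutral conditions that leave the vinyl triflate intact.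

Step 6
Reactants: 9 3-hydroxy-3-methylbutanoic acid; 10 (R)-4-benzyloxazolidin-2-one
Product: 12 (4R)-4-benzyl-3-(3-hydroxy-3-methylbutanoyl)-1,3-oxazolidin-2-one, via mixed pivalic anhydride 11 (not isolated)
Conditions: t-BuCOCl, Et3N, THF, −20 °C; then 10, LiCl, −20 °C to rt
Reagents that add atoms: 10 (R)-4-benzyloxazolidin-2-one, O=C1N[C@H](Cc2ccccc2)CO1
Why: N-Acylation of the oxazolidinone through the mixed pivalic anhydride should proceed with the unreactive tertiary hydroxyl left free.

Step 7
Reactants: 12 hydroxy imide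
Product: 13 (4R)-4-benzyl-3-[3-methyl-3-(triethylsilyloxy)butanoyl]-1,3-oxazolidin-2-one
Conditions: Et3SiOTf, 2,6-lutidine, CH2Cl2, 0 °C
Reagents that add atoms: triethylsilyl trifluoromethanesulfonate, CC[Si](CC)(CC)OS(=O)(=O)C(F)(F)F
Why: Silyl triflate protection of the tertiary alcohol removes the acidic OH before enolisation.

Step 8
Reactants: 8 allylic bromide; 13 silyloxy imide
Product: 15 (4R)-4-benzyl-3-[(2R)-3-methyl-2-({(5S)-5-methyl-2-[(trifluoromethanesulfonyl)oxy]cyclopent-1-en-1-yl}methyl)-3-(triethylsilyloxy)butanoyl]-1,3-oxazolidin-2-one, via sodium Z-enolate 14 (not isolated)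
Conditions: NaN(SiMe3)2, THF, −78 °C; then 8, −78 to −30 °C
Reagents that add atoms: 13 silyloxy imide, CC[Si](CC)(CC)OC(C)(C)CC(=O)N1[C@H](Cc2ccccc2)COC1=O
Why: Evans auxiliary-controlled enolate alkylation: the chelated Z-enolate 14 is attacked by the allylic bromide on the face opposite the benzyl group, which should set the R configuration at the new α-carbon (the later C-5).

Step 9
Reactants: 15 alkylated imide
Product: 16 (3S)-2-[(2S)-2-(hydroxymethyl)-3-methyl-3-(triethylsilyloxy)butyl]-3-methylcyclopent-1-en-1-yl trifluoromethanesulfonate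
Conditions: LiBH4, MeOH (1 equiv), THF, 0 °C
Reagents that add atoms: none
Why: Reductive cleavage of the imide with LiBH4 should give the primary alcohol without touching the α-stereocentre or the vinyl triflate, and releases the auxiliary.

Step 10
Reactants: 16 triflate alcohol; 17 4,4,5,5-tetramethyl-2-(prop-1-en-2-yl)-1,3,2-dioxaborolane
Product: 18 (2S)-3-methyl-2-{[(5S)-5-methyl-2-(prop-1-en-2-yl)cyclopent-1-en-1-yl]methyl}-3-(triethylsilyloxy)butan-1-ol
Conditions: Pd(PPh3)4 (5 mol %), K3PO4, dioxane/H2O, 80 °C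
Reagents that add atoms: 17 isopropenylboronic acid pinacol ester, CC(=C)B1OC(C)(C)C(C)(C)O1
Why: Suzuki–Miyaura coupling of the cyclopentenyl triflate with the isopropenyl boronate installs the 2-substituted 1,3-diene; free hydroxyl and silyl ether are tolerated.

Step 11
Reactants: 18 dienol
Product: 19 (2R)-3-methyl-2-{[(5S)-5-methyl-2-(prop-1-en-2-yl)cyclopent-1-en-1-yl]methyl}-3-(triethylsilyloxy)butanal
Conditions: Dess–Martin periodinane, CH2Cl2, 0 °C to rt
Reagents that add atoms: none
Why: Dess–Martin oxidation under non-basic conditions should give the α-branched aldehyde without epimerisation.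

Step 12
Reactants: 19 4,6-dienal
Product: 20 (3S,3aS,5R)-3,8-dimethyl-5-[2-(triethylsilyloxy)propan-2-yl]-2,3,3a,4,5,7-hexahydroazulen-6(1H)-one
Conditions: [Rh(nbd)(dppe)]BF4 (10 mol %; nbd removed with H2, then Ar), ClCH2CH2Cl, 65 °C
Reagents that add atoms: none
Why: Oxidative addition of the aldehyde C–H bond to the cationic monovalent rhodium centre gives a trivalent acyl rhodium hydride held over the s-cis diene by the two-carbon tether; the hydride is transferred to the ring carbon carrying the tether, leaving an η3-allyl over C-8a, C-8 and the terminal CH2, and acyl–allyl reductive elimination at the CH2 terminus closes the ring. The closest known reaction type is the rhodium-catalysed intramolecular hydroacylation of 4,6-dienals to cyclohept-3-enones. The seven-membered ring is closed by C–C bond formation between the acyl carbon and the diene terminus remote from the tether (a 1,4-addition of acyl and H across the diene, 7-endo with respect to the isopropenyl unit), so the tetrasubstituted C-8=C-8a double bond arises in the only geometry the ring allows. The one new stereocentre, C-3a, should be set by hydride delivery from rhodium on the cyclopentene face opposite the adjacent C-3 methyl group, which places H-3a cis to H-3 as the target requires; C-5, α to the carbonyl, is carried through unchanged under the neutral conditions. The step needs reductive elimination to the seven- and not the five-membered ring, and this is secured because the competing allyl terminus is a fully substituted ring carbon that would have to become quaternary.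

Step 13
Reactants: 20 silyloxy ketone
Product: 21 (3S,3aS,5R)-5-(2-hydroxypropan-2-yl)-3,8-dimethyl-2,3,3a,4,5,7-hexahydroazulen-6(1H)-one
Conditions: HF·pyridine, pyridine, THF, 0 °C
Reagents that add atoms: none
Why: Buffered fluoride cleavage of the tertiary triethylsilyl ether avoids base (retro-aldol, alkene conjugation) and strong acid (dehydration, alkene migration).

Step 14
Reactants: 21 β-hydroxy ketone
Product: 22 (3S,3aS,5S,6S)-5-(2-hydroxypropan-2-yl)-3,8-dimethyl-1,2,3,3a,4,5,6,7-octahydroazulen-6-ol
Conditions: Me4NBH(OAc)3, MeCN/AcOH, −30 °C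
Reagents that add atoms: none
Why: Evans–Saksena hydroxyl-directed reduction: the tertiary hydroxyl exchanges onto boron and delivers hydride intramolecularly to the carbonyl face on the side of the hydroxyisopropyl group, which should place the new hydroxyl trans to that group (6S).

Step 15
Reactants: 22 diol; 23 (E)-4-acetoxycinnamic acid
Product: 24 (3S,3aS,5S,6S)-5-(2-hydroxypropan-2-yl)-3,8-dimethyl-1,2,3,3a,4,5,6,7-octahydroazulen-6-yl (2E)-3-[4-(acetyloxy)phenyl]prop-2-enoate
Conditions: DCC, DMAP (cat.), CH2Cl2, 0 °C to rt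
Reagents that add atoms: 23 (E)-4-acetoxycinnamic acid, CC(=O)Oc1ccc(/C=C/C(=O)O)cc1
Why: Steglich esterification should acylate only the secondary hydroxyl, the tertiary alcohol being too hindered, with retention at C-6 and of the E-alkene.

Step 16
Reactants: 24 acetate-protected ester
Product: 25 (3S,3aS,5S,6S)-5-(2-hydroxypropan-2-yl)-3,8-dimethyl-1,2,3,3a,4,5,6,7-octahydroazulen-6-yl (2E)-3-(4-hydroxyphenyl)prop-2-enoate (CNP0403230.1)
Conditions: K2CO3 (cat.), MeOH, 0 °C
Reagents that add atoms: none
Why: Mild methanolysis (transesterification) should cleave the aryl acetate much faster than the hindered secondary cinnamate ester and free the phenol.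

## Compound list

1 | (S)-(−)-pulegone, (5S)-5-methyl-2-(propan-2-ylidene)cyclohexan-1-one | C[C@H]1CCC(=C(C)C)C(=O)C1 | starting material
2 | (5S)-2-bromo-2-(2-bromopropan-2-yl)-5-methylcyclohexan-1-one (pulegone dibromide) | C[C@H]1CCC(Br)(C(C)(C)Br)C(=O)C1 | intermediate
3 | methyl (5S)-5-methyl-2-(propan-2-ylidene)cyclopentane-1-carboxylate | COC(=O)C1[C@@H](C)CCC1=C(C)C | intermediate
4 | methyl (7S)-3,3,7-trimethyl-1,2,4-trioxaspiro[4.4]nonane-6-carboxylate (secondary ozonide) | COC(=O)C1[C@@H](C)CCC12OOC(C)(C)O2 | intermediate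
5 | methyl (1RS,2S)-2-methyl-5-oxocyclopentane-1-carboxylate | COC(=O)C1[C@@H](C)CCC1=O | intermediate
6 | methyl (5S)-5-methyl-2-[(trifluoromethanesulfonyl)oxy]cyclopent-1-ene-1-carboxylate | COC(=O)C1=C(OS(=O)(=O)C(F)(F)F)CC[C@@H]1C | intermediate
7 | (3S)-2-(hydroxymethyl)-3-methylcyclopent-1-en-1-yl trifluoromethanesulfonate | OCC1=C(OS(=O)(=O)C(F)(F)F)CC[C@@H]1C | intermediate
8 | (3S)-2-(bromomethyl)-3-methylcyclopent-1-en-1-yl trifluoromethanesulfonate | BrCC1=C(OS(=O)(=O)C(F)(F)F)CC[C@@H]1C | intermediate
9 | 3-hydroxy-3-methylbutanoic acid | CC(C)(O)CC(=O)O | starting material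
10 | (R)-4-benzyloxazolidin-2-one | O=C1N[C@H](Cc2ccccc2)CO1 | starting material
11 | 3-hydroxy-3-methylbutanoic pivalic anhydride | CC(C)(O)CC(=O)OC(=O)C(C)(C)C | intermediate
12 | (4R)-4-benzyl-3-(3-hydroxy-3-methylbutanoyl)-1,3-oxazolidin-2-one | CC(C)(O)CC(=O)N1[C@H](Cc2ccccc2)COC1=O | intermediate
13 | (4R)-4-benzyl-3-[3-methyl-3-(triethylsilyloxy)butanoyl]-1,3-oxazolidin-2-one | CC[Si](CC)(CC)OC(C)(C)CC(=O)N1[C@H](Cc2ccccc2)COC1=O | intermediate
14 | sodium (Z)-enolate of 13 | CC[Si](CC)(CC)OC(C)(C)/C=C(\[O-])N1[C@H](Cc2ccccc2)COC1=O.[Na+] | intermediate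
15 | (4R)-4-benzyl-3-[(2R)-3-methyl-2-({(5S)-5-methyl-2-[(trifluoromethanesulfonyl)oxy]cyclopent-1-en-1-yl}methyl)-3-(triethylsilyloxy)butanoyl]-1,3-oxazolidin-2-one | C[C@H]1CCC(OS(=O)(=O)C(F)(F)F)=C1C[C@H](C(C)(C)O[Si](CC)(CC)CC)C(=O)N1[C@H](Cc2ccccc2)COC1=O | intermediate
16 | (3S)-2-[(2S)-2-(hydroxymethyl)-3-methyl-3-(triethylsilyloxy)butyl]-3-methylcyclopent-1-en-1-yl trifluoromethanesulfonate | C[C@H]1CCC(OS(=O)(=O)C(F)(F)F)=C1C[C@H](C(C)(C)O[Si](CC)(CC)CC)CO | intermediate
17 | 4,4,5,5-tetramethyl-2-(prop-1-en-2-yl)-1,3,2-dioxaborolane | CC(=C)B1OC(C)(C)C(C)(C)O1 | starting material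
18 | (2S)-3-methyl-2-{[(5S)-5-methyl-2-(prop-1-en-2-yl)cyclopent-1-en-1-yl]methyl}-3-(triethylsilyloxy)butan-1-ol | C[C@H]1CCC(C(C)=C)=C1C[C@H](C(C)(C)O[Si](CC)(CC)CC)CO | intermediate
19 | (2R)-3-methyl-2-{[(5S)-5-methyl-2-(prop-1-en-2-yl)cyclopent-1-en-1-yl]methyl}-3-(triethylsilyloxy)butanal | C[C@H]1CCC(C(C)=C)=C1C[C@H](C(C)(C)O[Si](CC)(CC)CC)C=O | intermediate
20 | (3S,3aS,5R)-3,8-dimethyl-5-[2-(triethylsilyloxy)propan-2-yl]-2,3,3a,4,5,7-hexahydroazulen-6(1H)-one | CC1=C2CC[C@H](C)[C@@H]2C[C@H](C(C)(C)O[Si](CC)(CC)CC)C(=O)C1 | intermediate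
21 | (3S,3aS,5R)-5-(2-hydroxypropan-2-yl)-3,8-dimethyl-2,3,3a,4,5,7-hexahydroazulen-6(1H)-one | CC1=C2CC[C@H](C)[C@@H]2C[C@H](C(C)(C)O)C(=O)C1 | intermediate
22 | (3S,3aS,5S,6S)-5-(2-hydroxypropan-2-yl)-3,8-dimethyl-1,2,3,3a,4,5,6,7-octahydroazulen-6-ol | CC1=C2CC[C@H](C)[C@@H]2C[C@H](C(C)(C)O)[C@@H](O)C1 | intermediate
23 | (E)-4-acetoxycinnamic acid | CC(=O)Oc1ccc(/C=C/C(=O)O)cc1 | starting material
24 | (3S,3aS,5S,6S)-5-(2-hydroxypropan-2-yl)-3,8-dimethyl-1,2,3,3a,4,5,6,7-octahydroazulen-6-yl (2E)-3-[4-(acetyloxy)phenyl]prop-2-enoate | CC1=C2CC[C@H](C)[C@@H]2C[C@H](C(C)(C)O)[C@@H](OC(=O)/C=C/c2ccc(OC(C)=O)cc2)C1 | intermediate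
25 | (3S,3aS,5S,6S)-5-(2-hydroxypropan-2-yl)-3,8-dimethyl-1,2,3,3a,4,5,6,7-octahydroazulen-6-yl (2E)-3-(4-hydroxyphenyl)prop-2-enoate | CC1=C2CC[C@H](C)[C@@H]2C[C@H](C(C)(C)O)[C@@H](OC(=O)/C=C/c2ccc(O)cc2)C1 | target

## Step count and risks

Total step count: 16. Longest linear sequence: 14 steps (steps 1–5 and 8–16, from 1).

**Step 12 (key step).** Hydride transfer to the fully substituted diene terminus may be slower than decarbonylation of the acyl rhodium hydride, and hydride delivery may not discriminate well between the two ring faces. The fallback sets out from 19 and comes back at 20, closing the ring by metathesis and setting C-3a by reduction.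
- Addition of CH2=CHMgBr (THF, −78 °C) to 19 should give the allylic alcohol F1 as a carbinol mixture.
- Ring-closing metathesis of its vinyl group with the isopropenyl group (second-generation Grubbs catalyst (H2IMes)(PCy3)Cl2Ru=CHPh, toluene, 80 °C) should close the seven-membered ring as the cycloheptadienol F2.
- Oxidation with MnO2 (CH2Cl2) should give the linearly conjugated dienone F3.
- Dissolving-metal reduction (Li, NH3/THF, t-BuOH, −78 °C; NH4Cl quench) should add hydrogen at the δ-carbon, the ring-fusion carbon, from the face opposite the ring methyl. Kinetic α-protonation of the dienolate should then give the β,γ-unsaturated ketone 20.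

**Step 8.** The hindered enolate 14 may lose triethylsilanolate by β-elimination faster than it is alkylated. The fallback sets out from 8 and 10 and comes back at 15, bringing in the tertiary oxygen only after the C–C bond is made.
- Acylation of 10 (n-BuLi, THF, −78 °C; 3-methylbut-2-enoyl chloride) should give the senecioyl imide F4.
- Its sodium dienolate (NaN(SiMe3)2, THF, −78 °C) should be alkylated by 8 at the α-carbon, anti to the benzyl group, to give the β,γ-unsaturated imide F5.
- Mukaiyama hydration of the isopropenyl group (Co(acac)2 cat., PhSiH3, O2, THF/i-PrOH) should give the tertiary alcohol F6; the electron-poor enol triflate alkene is inert.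
- Silylation (Et3SiOTf, 2,6-lutidine) should give 15.

**Step 14.** Intermolecular hydride delivery may compete with the directed pathway, giving poor facial selectivity at C-6. The fallback sets out from 21 and comes back at 24, making the other epimer on purpose and inverting it during esterification.
- Reduction of 21 with the bulky hydride LiBH(s-Bu)3 (THF, −78 °C), which attacks anti to the C-5 substituent, should give the cis-diol F7.
- Mitsunobu esterification of F7 with 23 (PPh3, diisopropyl azodicarboxylate, toluene, 0 °C to rt) should invert C-6 and give 24 directly.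

Further compounds
F1 | step 12 | (4S)-5-methyl-4-{[(5S)-5-methyl-2-(prop-1-en-2-yl)cyclopent-1-en-1-yl]methyl}-5-(triethylsilyloxy)hex-1-en-3-ol | C[C@H]1CCC(C(C)=C)=C1C[C@H](C(C)(C)O[Si](CC)(CC)CC)C(O)C=C
F2 | step 12 | (3S,5S,6RS)-3,8-dimethyl-5-[2-(triethylsilyloxy)propan-2-yl]-1,2,3,4,5,6-hexahydroazulen-6-ol | CC1=CC(O)[C@@H](C(C)(C)O[Si](CC)(CC)CC)CC2=C1CC[C@@H]2C
F3 | step 12 | (3S,5R)-3,8-dimethyl-5-[2-(triethylsilyloxy)propan-2-yl]-2,3,4,5-tetrahydroazulen-6(1H)-one | CC1=CC(=O)[C@@H](C(C)(C)O[Si](CC)(CC)CC)CC2=C1CC[C@@H]2C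
F4 | step 8 | (4R)-4-benzyl-3-(3-methylbut-2-enoyl)-1,3-oxazolidin-2-one | CC(C)=CC(=O)N1[C@H](Cc2ccccc2)COC1=O
F5 | step 8 | (4R)-4-benzyl-3-[(2R)-3-methyl-2-({(5S)-5-methyl-2-[(trifluoromethanesulfonyl)oxy]cyclopent-1-en-1-yl}methyl)but-3-enoyl]-1,3-oxazolidin-2-one | C[C@H]1CCC(OS(=O)(=O)C(F)(F)F)=C1C[C@H](C(C)=C)C(=O)N1[C@H](Cc2ccccc2)COC1=O
F6 | step 8 | (4R)-4-benzyl-3-[(2R)-3-hydroxy-3-methyl-2-({(5S)-5-methyl-2-[(trifluoromethanesulfonyl)oxy]cyclopent-1-en-1-yl}methyl)butanoyl]-1,3-oxazolidin-2-one | C[C@H]1CCC(OS(=O)(=O)C(F)(F)F)=C1C[C@H](C(C)(C)O)C(=O)N1[C@H](Cc2ccccc2)COC1=O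
F7 | step 14 | (3S,3aS,5S,6R)-5-(2-hydroxypropan-2-yl)-3,8-dimethyl-1,2,3,3a,4,5,6,7-octahydroazulen-6-ol | CC1=C2CC[C@H](C)[C@@H]2C[C@H](C(C)(C)O)[C@H](O)C1
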